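**Easy count.** Counting turnovers is the easy step. I take each link to spend one first end group and one second end group, so I divide the smaller of c(first end groups) and c(second end groups) by c(first end groups). This share of links that the charge can pay for, 90.0% in the flask, is the turnover ceiling, and in the flask second end groups are the limiting reagent.

| setting | violet | ochre | amber | flask |
|---|---|---|---|---|
| first end groups | 0.27 M | 0.27 M | 0.14 M | 0.27 M |
| second end groups | 0.243 M | 0.243 M | 0.243 M | 0.243 M |
| protic impurity | 0.0067 M | 0.010 M | 0.0135 M | 0.0135 M |
| remark | run made earlier | run made earlier | run made earlier |  |
| time |  |  |  | 15 d |

- violet (time / d: links / %): 1.25: 89.7; 2.08: 88.2; 3.00: 89.1; 5.00: 88.7; 10.0: 89.3; 15.0: 89.5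
- ochre (time / d: links / %): 2.50: 89.1; 5.00: 89.1; 8.00: 88.7; 10.0: 89.5; 12.0: 90.0; 15.0: 89.0
- amber (time / d: links / %): 1.25: 100.1; 4.00: 99.8; 8.00: 100.4; 10.0: 99.7; 15.0: 101.0

(standard deviation of a reading: 0.5 percentage points)

- the reaction counts as stopped when no species that holds the first end groups changes by six tenths of a point or more over the second half of the time

- at 15 d, what has stopped the reaction, if anything has (the second end groups has run out first / all of the first end groups has reacted / it is still moving)
- the links standing at 15 d, as a percentage of the first end groups charged

**Drawn curve.** The flask's curve should start steeply, since violet, with the same end-group charges, already reads 89.7% at 1.25 d, an average slope of 0.194 M d⁻¹ as a reading. The knee therefore lies before that first reading. Beyond it, the violet and ochre readings run flat between 88.2% and 90.0%, at or under their ceiling of 90.0%. Amber, with the flask's impurity, reads 99.7% to 101.0% against a ceiling of 100%. The whole impurity charge taking second end groups one for one would put violet at 87.5%, lower than its lowest reading. So I commit to a level just under the ceiling, with second end groups out first.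

**The forecast.** The forecast says the second end groups has run out first and puts the links at 89.2%, from 88.4% to 90%: “so I expect the same plateau”.

**The result.** In the flask at 15 d, the answer is that the second end groups has run out first, and links stand at 89.0%. The flask's second end groups fall under 2% of their charge by 0.165 d, earlier than violet's first reading. Taking the flask's 0.00278 M of quenched reagent from the second end groups before dividing lowers its ceiling from 90.0% to 89.0%.

    first end groups + second end groups → links + released group (k = 0.00430 M⁻¹ s⁻¹)
    crystals ⇌ released group, rate k2*(cs2 - [released group]) while solid is left; crystals form when [released group] > cs2 (solubility = 0.110 M, k = 0.00280 s⁻¹)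
    second end groups + protic impurity → quenched reagent (k = 4.50 × 10⁻⁴ M⁻¹ s⁻¹)

**Second flask.** The neighbour flask with 0.46 M of first end groups has a ceiling of 52.8%, so I expect its links just below that. It gives 52.6%, with 47.4% of its first end groups left.

The earlier runs and the new flask were generated by integration for substances that don't exist, noise included.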